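I followed product in a closed, stirred vessel at constant temperature, where starting material meets partner.

| flask | starting material | partner | time |
|---|---|---|---|
| blue | 1.00 M | 1.00 M |  |
| green | 0.400 M | 0.400 M |  |
| ochre | 1.00 M | 0.500 M |  |
| amber | 3.00 M | 1.00 M | 50 min |

| run | time / min | [product] / M |
|---|---|---|
| blue run | 2.0 | 0.035 |
| blue run | 3.2 | 0.053 |
| blue run | 5.0 | 0.088 |
| blue run | 7.9 | 0.115 |
| blue run | 13 | 0.182 |
| blue run | 20 | 0.248 |
| blue run | 32 | 0.301 |
| blue run | 50 | 0.337 |
| green run | 2.0 | 0.003 |
| green run | 3.2 | 0.011 |
| green run | 5.0 | 0.027 |
| green run | 7.9 | 0.031 |
| green run | 13 | 0.044 |
| green run | 20 | 0.069 |
| green run | 32 | 0.056 |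
| green run | 50 | 0.084 |
| ochre run | 2.0 | 0.019 |
| ochre run | 3.2 | 0.023 |
| ochre run | 5.0 | 0.033 |
| ochre run | 7.9 | 0.069 |
| ochre run | 13 | 0.089 |
| ochre run | 20 | 0.140 |
| ochre run | 32 | 0.163 |
| ochre run | 50 | 0.212 |

(standard deviation of a reading: 0.008 M)

- Overall: starting material + partner -> product.
- Constant volume, constant temperature.
- What is held in complexes is read along with the free species.
- "The second partner" is partner.
- An order is taken over about fifteen percent of the charge, up and down.

- how the opening rate goes with [partner] round the charge of the blue run: the exponent of the rate at two percent of starting material gone to product
- how the opening rate goes with [starting material] round the charge of the blue run: the exponent of the rate at two percent of starting material gone to product (one fixed amount of product, the same in the runs compared)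
- product in the amber run at 50 min, as a share of the starting material charged

To damp the scatter, I summed each run's readings up to 13 min, which gave 0.473 M for the blue run, 0.233 M for the ochre run and 0.116 M for the green run. The ochre sum stood at 0.493 of the blue sum on half the partner, so I read the order in partner as 1.02. The green run had both charges at 0.400 of those of the blue run and its sum stood at 0.245 of the blue sum, so the two charges together carry an exponent of 1.53. Taking off the partner's share leaves 0.512. I carried this reading forward as the charge exponent, an apparent order: the power of the starting material charge left in the early product once the partner's power is taken off.

The forecast gave 1 for partner, 0.55 for starting material and 20.5% for the amber run, holding that “this is equilibrium rather than simple slowing”. My charge exponent stood lower than its order in starting material.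

The simulation gave 1.0 for partner, 0.64 for starting material and 22.9% for the amber run.

    starting material + partner → product (0.05268 /M/min)
    starting material → decomposed substrate (0.07860 /min)
    2 starting material ⇌ idle substrate dimer, settled at all times (2.600 /M)

In this scheme, starting material also goes to decomposed substrate and sits as idle substrate dimer. A power law fitted over all runs put the best order in starting material at 1.4 and forecast 30.4% for the amber run. The amber run has the partner charge of the blue run, so I scaled the blue product at 50 min, 0.337 M, by the charge ratio raised to the charge exponent. That gave 19.7% of the amber charge, below the 22.9% the amber run reached.

(The numbers in the tables are calculated from invented constants.)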